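**Retrosynthetic overview**
1. Last skeletal bond made: the side-chain C7''–O bond, by syn hydro-oxygenation of an (E)-2,3-diarylallyl alcohol; this one step fixes C7'' and C8'' together, and only benzyl ethers remain to be removed.
2. The alkene comes from a Suzuki coupling of a ring B aryl bromide (already on the lactone) with a (Z)-2-bromocinnamyl alcohol made from O-benzylvanillin (ring C).
3. The trans-dibenzyl lactone comes from anti-selective enolate benzylation (ring A) of an (R)-β-benzyl-γ-butyrolactone.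
4. That lactone derives from 5-bromovanillin by Stobbe condensation, asymmetric hydrogenation, ester reduction and C–O lactonization.
5. Ring order: the three benzene rings are bought; the butyrolactone is closed in step 4; no other ring is formed.

Assumption: the facial sense of the two chiral catalysts (steps 3 and 10) is assigned by analogy with close substrates; if a first run shows the opposite sense, the antipodal ligand is used.
Locants: ring A = benzyl on lactone C3, ring B = benzyl on lactone C4, ring C = aryl of the diol arm; C7'' = carbinol CH, C8'' = CH on ring B, C9'' = CH2OH.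

**Route**

Step 1
Reactants: 1 5-bromovanillin (3-bromo-4-hydroxy-5-methoxybenzaldehyde)
Product: 2 4-(benzyloxy)-3-bromo-5-methoxybenzaldehyde
Conditions: BnBr, K2CO3, DMF, 60 °C
Reagents that add atoms: benzyl bromide BrCc1ccccc1
Why: Williamson etherification of the phenoxide; the benzyl ether withstands the alkoxide, hydride and organometallic steps that follow, and no stereocentre is involved.

Step 2
Reactants: 2 4-(benzyloxy)-3-bromo-5-methoxybenzaldehyde, 3 dimethyl succinate
Product: 4 (E)-4-[4-(benzyloxy)-3-bromo-5-methoxyphenyl]-3-(methoxycarbonyl)but-3-enoic acid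
Conditions: NaOMe, MeOH, reflux; then aq HCl
Reagents that add atoms: none
Why: Stobbe condensation: the succinate enolate adds to the aldehyde, the alkoxide closes to a paraconate, and base-induced ring opening gives the (E)-alkylidene half-ester regioselectively (conjugated ester kept, CH2CO2H freed).

Step 3
Reactants: 4 (E)-4-[4-(benzyloxy)-3-bromo-5-methoxyphenyl]-3-(methoxycarbonyl)but-3-enoic acid
Product: 5 (R)-4-[4-(benzyloxy)-3-bromo-5-methoxyphenyl]-3-(methoxycarbonyl)butanoic acid
Conditions: [Rh(cod)2]BF4 (0.5 mol %), (S,S)-Et-DuPhos (0.55 mol %), NaOMe (10 mol %), H2 (5 bar), MeOH, rt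
Reagents that add atoms: none
Why: Asymmetric hydrogenation of an itaconate-type Stobbe half-ester by a cationic monovalent rhodium bisphospholane catalyst; carboxylate and alkene chelate the metal so H2 is delivered to one face, setting the future lactone C4 as R, while the aryl bromide and benzyl ether are inert.

Step 4
Reactants: 5 (R)-4-[4-(benzyloxy)-3-bromo-5-methoxyphenyl]-3-(methoxycarbonyl)butanoic acid
Product: 7 (R)-4-[4-(benzyloxy)-3-bromo-5-methoxybenzyl]dihydrofuran-2(3H)-one, via hydroxy acid 6 (not isolated)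
Conditions: KOH (1 equiv), EtOH; CaCl2, NaBH4, −10 °C → rt; then 3 M HCl, rt
Reagents that add atoms: none
Why: Ca(BH4)2 made in the flask reduces the methyl ester but not the potassium carboxylate, and acidification closes the γ-lactone C–O bond (acid-catalysed lactonization) without touching the stereocentre.

Step 5
Reactants: 8 4-(benzyloxy)-3-methoxybenzyl alcohol
Product: 9 4-(benzyloxy)-3-methoxybenzyl bromide
Conditions: PBr3, Et2O, 0 °C
Reagents that add atoms: phosphorus tribromide BrP(Br)Br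
Why: SN2 bromination of the benzylic alcohol through its phosphite ester (PBr3 bromination); the bromide is used directly in step 6.

Step 6
Reactants: 7 (R)-4-[4-(benzyloxy)-3-bromo-5-methoxybenzyl]dihydrofuran-2(3H)-one, 9 4-(benzyloxy)-3-methoxybenzyl bromide
Product: 10 (3R,4R)-3-[4-(benzyloxy)-3-methoxybenzyl]-4-[4-(benzyloxy)-3-bromo-5-methoxybenzyl]dihydrofuran-2(3H)-one
Conditions: LiN(SiMe3)2, THF, −78 °C; then 9, −78 → −30 °C
Reagents that add atoms: none
Why: Lactone enolate alkylation: the benzylic bromide approaches anti to the C4 benzyl group, so C3 is set R and the ring is trans (3R,4R); the aryl bromide is untouched by the amide base at −78 °C.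

Step 7
Reactants: 11 4-(benzyloxy)-3-methoxybenzaldehyde (O-benzylvanillin), 12 ethyl bromo(triphenylphosphoranylidene)acetate
Product: 13 ethyl (Z)-3-[4-(benzyloxy)-3-methoxyphenyl]-2-bromoacrylate
Conditions: toluene, 90 °C
Reagents that add atoms: none
Why: Wittig olefination with a stabilised α-bromo ylide, which places the ester trans to the aryl group and so gives the (Z)-α-bromoacrylate (bromine cis to aryl).

Step 8
Reactants: 13 ethyl (Z)-3-[4-(benzyloxy)-3-methoxyphenyl]-2-bromoacrylate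
Product: 14 (Z)-3-[4-(benzyloxy)-3-methoxyphenyl]-2-bromoprop-2-en-1-ol
Conditions: i-Bu2AlH (2.3 equiv), CH2Cl2, −78 °C; aq potassium sodium tartrate
Reagents that add atoms: none
Why: 1,2-Reduction of the conjugated ester to the allylic alcohol by i-Bu2AlH at −78 °C, which leaves the vinyl bromide and the alkene geometry untouched.

Step 9
Reactants: 10 (3R,4R)-3-[4-(benzyloxy)-3-methoxybenzyl]-4-[4-(benzyloxy)-3-bromo-5-methoxybenzyl]dihydrofuran-2(3H)-one, 14 (Z)-3-[4-(benzyloxy)-3-methoxyphenyl]-2-bromoprop-2-en-1-ol, 15 bis(pinacolato)diboron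
Product: 17 (3R,4R)-3-[4-(benzyloxy)-3-methoxybenzyl]-4-{4-(benzyloxy)-3-[(E)-1-(4-benzyloxy-3-methoxyphenyl)-3-hydroxyprop-1-en-2-yl]-5-methoxybenzyl}dihydrofuran-2(3H)-one, via arylboronic pinacol ester 16 (not isolated)
Conditions: 10, 15, PdCl2(dppf) (5 mol %), KOAc, 1,4-dioxane, 90 °C; then 14, aq K3PO4, 80 °C; dilute HCl work-up
Reagents that add atoms: none
Why: Miyaura borylation of the aryl bromide, then Suzuki–Miyaura coupling on zerovalent palladium in the same flask; coupling proceeds with retention at the alkenyl bromide, so ring B replaces bromine cis to ring C (E alkene), and the trans lactone, being the thermodynamic isomer, recloses on acidic work-up if base opens it.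

Step 10
Reactants: 17 (3R,4R)-3-[4-(benzyloxy)-3-methoxybenzyl]-4-{4-(benzyloxy)-3-[(E)-1-(4-benzyloxy-3-methoxyphenyl)-3-hydroxyprop-1-en-2-yl]-5-methoxybenzyl}dihydrofuran-2(3H)-one, 18 dimethoxy(methyl)silane
Product: 21 (3R,4R)-3-[4-(benzyloxy)-3-methoxybenzyl]-4-{4-(benzyloxy)-3-[(1R,2R)-1-(4-benzyloxy-3-methoxyphenyl)-1,3-dihydroxypropan-2-yl]-5-methoxybenzyl}dihydrofuran-2(3H)-one, via mono-silyl ether 19 (not isolated), via bis-silyl ether 20 (not isolated)
Conditions: Cu(OAc)2 (5 mol %), (S)-DTBM-SEGPHOS (5.5 mol %), 18 (4 equiv), THF, rt, 1 h; then Me3SiOOSiMe3 (1.5 equiv, syringe pump, 6 h), 40 °C; then K2CO3 (cat.), MeOH, 0 °C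
Reagents that add atoms: bis(trimethylsilyl) peroxide C[Si](C)(C)OO[Si](C)(C)C
Why: Proposed new method: copper hydride-catalysed enantioselective syn hydro-oxygenation of a trisubstituted 1,2-diarylalkene. The bisphosphine-ligated monovalent copper hydride LCu–H first silylates the free hydroxyl by dehydrogenative Si–O coupling, then adds suprafacially across C7''=C8'' with copper on the less substituted benzylic C7'' and hydride on C8''; the ligand selects one alkene face, so C8'' and C7'' are fixed together as the erythro (1R,2R) pair. The benzylic alkylcopper is then oxidised at the electrophilic peroxide oxygen with retention (oxidative addition to trivalent copper, C–O reductive elimination), giving the C7''–OSiMe3 bond and LCu–OSiMe3, which the hydrosilane returns to LCu–H. Copper sits 1,3 to the C9'' oxygen, so β-alkoxide elimination is impossible. The closest known reaction type is copper hydride-catalysed asymmetric hydroamination of styrenes with O-benzoylhydroxylamines (same hydrocupration, N–O in place of O–O electrophile), together with the use of bis(trimethylsilyl) peroxide as an electrophilic hydroxyl source for organolithium and Grignard reagents.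

Step 11
Reactants: 21 (3R,4R)-3-[4-(benzyloxy)-3-methoxybenzyl]-4-{4-(benzyloxy)-3-[(1R,2R)-1-(4-benzyloxy-3-methoxyphenyl)-1,3-dihydroxypropan-2-yl]-5-methoxybenzyl}dihydrofuran-2(3H)-one
Product: 22 (3R,4R)-4-{4-hydroxy-3-[(1R,2R)-1,3-dihydroxy-1-(4-hydroxy-3-methoxyphenyl)propan-2-yl]-5-methoxybenzyl}-3-(4-hydroxy-3-methoxybenzyl)dihydrofuran-2(3H)-one (CNP0109231.2)
Conditions: H2 (1 atm), Pd/C (10 wt % Pd), EtOAc–EtOH, rt, stopped at full debenzylation
Reagents that add atoms: none
Why: Hydrogenolysis of the three aryl benzyl ethers over Pd/C under neutral conditions, which keeps the secondary benzylic C7''–OH, the lactone and all four stereocentres.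

**Compound list**
1 | 5-bromovanillin (3-bromo-4-hydroxy-5-methoxybenzaldehyde) | O=Cc1cc(Br)c(O)c(OC)c1 | starting material
2 | 4-(benzyloxy)-3-bromo-5-methoxybenzaldehyde | O=Cc1cc(Br)c(OCc2ccccc2)c(OC)c1 | intermediate
3 | dimethyl succinate | COC(=O)CCC(=O)OC | starting material
4 | (E)-4-[4-(benzyloxy)-3-bromo-5-methoxyphenyl]-3-(methoxycarbonyl)but-3-enoic acid | COC(=O)/C(CC(=O)O)=C/c1cc(Br)c(OCc2ccccc2)c(OC)c1 | intermediate
5 | (R)-4-[4-(benzyloxy)-3-bromo-5-methoxyphenyl]-3-(methoxycarbonyl)butanoic acid | COC(=O)[C@@H](CC(=O)O)Cc1cc(Br)c(OCc2ccccc2)c(OC)c1 | intermediate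
6 | (R)-4-[4-(benzyloxy)-3-bromo-5-methoxyphenyl]-3-(hydroxymethyl)butanoic acid (hydroxy acid, not isolated) | OC[C@@H](CC(=O)O)Cc1cc(Br)c(OCc2ccccc2)c(OC)c1 | intermediate
7 | (R)-4-[4-(benzyloxy)-3-bromo-5-methoxybenzyl]dihydrofuran-2(3H)-one | O=C1C[C@@H](Cc2cc(Br)c(OCc3ccccc3)c(OC)c2)CO1 | intermediate
8 | 4-(benzyloxy)-3-methoxybenzyl alcohol | OCc1ccc(OCc2ccccc2)c(OC)c1 | starting material
9 | 4-(benzyloxy)-3-methoxybenzyl bromide | BrCc1ccc(OCc2ccccc2)c(OC)c1 | intermediate
10 | (3R,4R)-3-[4-(benzyloxy)-3-methoxybenzyl]-4-[4-(benzyloxy)-3-bromo-5-methoxybenzyl]dihydrofuran-2(3H)-one | COc1cc(C[C@H]2C(=O)OC[C@@H]2Cc2cc(OC)c(OCc3ccccc3)c(Br)c2)ccc1OCc1ccccc1 | intermediate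
11 | 4-(benzyloxy)-3-methoxybenzaldehyde (O-benzylvanillin) | O=Cc1ccc(OCc2ccccc2)c(OC)c1 | starting material
12 | ethyl bromo(triphenylphosphoranylidene)acetate | CCOC(=O)C(Br)=P(c1ccccc1)(c1ccccc1)c1ccccc1 | starting material
13 | ethyl (Z)-3-[4-(benzyloxy)-3-methoxyphenyl]-2-bromoacrylate | CCOC(=O)/C(Br)=C/c1ccc(OCc2ccccc2)c(OC)c1 | intermediate
14 | (Z)-3-[4-(benzyloxy)-3-methoxyphenyl]-2-bromoprop-2-en-1-ol | OC/C(Br)=C/c1ccc(OCc2ccccc2)c(OC)c1 | intermediate
15 | bis(pinacolato)diboron | CC1(C)OB(OC1(C)C)B1OC(C)(C)C(C)(C)O1 | starting material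
16 | pinacol boronate of 10 (Bpin in place of Br on ring B; not isolated) | COc1cc(C[C@H]2C(=O)OC[C@@H]2Cc2cc(OC)c(OCc3ccccc3)c(B3OC(C)(C)C(C)(C)O3)c2)ccc1OCc1ccccc1 | intermediate
17 | (3R,4R)-3-[4-(benzyloxy)-3-methoxybenzyl]-4-{4-(benzyloxy)-3-[(E)-1-(4-benzyloxy-3-methoxyphenyl)-3-hydroxyprop-1-en-2-yl]-5-methoxybenzyl}dihydrofuran-2(3H)-one (rings B and C cis on the alkene) | COc1cc(C[C@H]2C(=O)OC[C@@H]2Cc2cc(OC)c(OCc3ccccc3)c(/C(CO)=C\c3ccc(OCc4ccccc4)c(OC)c3)c2)ccc1OCc1ccccc1 | intermediate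
18 | dimethoxy(methyl)silane | CO[SiH](C)OC | starting material
19 | C9''-O-[dimethoxy(methyl)silyl] ether of 17 (mono-silyl ether, not isolated) | COc1cc(C[C@H]2C(=O)OC[C@@H]2Cc2cc(OC)c(OCc3ccccc3)c(/C(CO[Si](C)(OC)OC)=C\c3ccc(OCc4ccccc4)c(OC)c3)c2)ccc1OCc1ccccc1 | intermediate
20 | C7''-O-trimethylsilyl, C9''-O-[dimethoxy(methyl)silyl] bis-ether of 21, (1R,2R) side chain (bis-silyl ether, not isolated) | COc1cc(C[C@H]2C(=O)OC[C@@H]2Cc2cc(OC)c(OCc3ccccc3)c([C@H](CO[Si](C)(OC)OC)[C@@H](O[Si](C)(C)C)c3ccc(OCc4ccccc4)c(OC)c3)c2)ccc1OCc1ccccc1 | intermediate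
21 | (3R,4R)-3-[4-(benzyloxy)-3-methoxybenzyl]-4-{4-(benzyloxy)-3-[(1R,2R)-1-(4-benzyloxy-3-methoxyphenyl)-1,3-dihydroxypropan-2-yl]-5-methoxybenzyl}dihydrofuran-2(3H)-one | COc1cc(C[C@H]2C(=O)OC[C@@H]2Cc2cc(OC)c(OCc3ccccc3)c([C@H](CO)[C@@H](O)c3ccc(OCc4ccccc4)c(OC)c3)c2)ccc1OCc1ccccc1 | intermediate
22 | (3R,4R)-4-{4-hydroxy-3-[(1R,2R)-1,3-dihydroxy-1-(4-hydroxy-3-methoxyphenyl)propan-2-yl]-5-methoxybenzyl}-3-(4-hydroxy-3-methoxybenzyl)dihydrofuran-2(3H)-one | COc1cc(C[C@H]2C(=O)OC[C@@H]2Cc2cc(OC)c(O)c([C@H](CO)[C@@H](O)c3ccc(O)c(OC)c3)c2)ccc1O | target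

**Step count and risks**
Total steps: 11. Longest linear sequence: 8 (steps 1, 2, 3, 4, 6, 9, 10, 11).

Steps most likely to fail:

Step 9 (one-flask borylation and Suzuki coupling). Risks are protodeboronation of the ortho-alkoxy arylboronate, base-induced loss of HBr from 14, and lactone opening. The fallback sets out from 14 (and uses 10) and comes back to the route at 17; it is a base-free Negishi coupling with reversed polarity. Alcohol 14 is silylated (TBSCl, imidazole, DMF) to (Z)-tert-butyldimethylsilyl ether F1. Bromine–lithium exchange (t-BuLi, 2 equiv, THF, −78 °C) gives alkenyllithium F2 with retention of geometry, and ZnCl2 converts it into alkenylzinc chloride F3. Coupling of this zinc reagent with aryl bromide 10 (Pd(OAc)2, SPhos, THF, 50 °C; the lactone tolerates organozinc reagents) gives silyl ether F4, and Bu4NF in THF releases 17.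

Step 10 (the proposed hydro-oxygenation). Risks are oxidation of the phosphine or direct reduction of the peroxide by LCu–H, slow hydrocupration of an electron-rich trisubstituted stilbene, and single-electron oxidation of the benzylic alkylcopper eroding the C7'' configuration. The fallback uses known chemistry, sets out from 17 and comes back at 21. Et3SiCl/imidazole gives triethylsilyl ether F5. Reagent-controlled asymmetric hydroboration with monoisopinocampheylborane IpcBH2 (freed from its TMEDA adduct with BF3·OEt2; THF, −25 °C; reagent enantiomer chosen on a model alkene) places boron on the less substituted C7'' and hydrogen on C8'' by syn addition. Oxidation in the same flask with NaBO3·4H2O, with retention, gives mono-silylated diol F6 with the same erythro (1R,2R) arm. Bu4NF/AcOH in THF then gives 21.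

Step 11 (hydrogenolysis). The risk is over-reduction of the 4-hydroxybenzylic C7''–OH once the para benzyl ether has gone. The fallback sets out from 21 and comes back at 22. Both hydroxyls are silylated (TBSOTf, 2,6-lutidine, CH2Cl2, 0 °C) to bis-silyl ether F7. Hydrogenolysis (H2, Pd/C (10 wt % Pd), EtOAc) then removes the three benzyl groups to give triphenol F8; the benzylic silyl ether resists C–O cleavage in a non-protic solvent. Bu4NF/AcOH in THF at 0 °C gives 22.

**Further compounds**
F1 | step 9 | (Z)-{[3-(4-benzyloxy-3-methoxyphenyl)-2-bromoprop-2-en-1-yl]oxy}(tert-butyl)dimethylsilane | CC(C)(C)[Si](C)(C)OC/C(Br)=C/c1ccc(OCc2ccccc2)c(OC)c1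
F2 | step 9 | (E)-{1-(4-benzyloxy-3-methoxyphenyl)-3-[(tert-butyldimethylsilyl)oxy]prop-1-en-2-yl}lithium (lithium cis to the aryl group) | [Li]/C(CO[Si](C)(C)C(C)(C)C)=C\c1ccc(OCc2ccccc2)c(OC)c1
F3 | step 9 | (Z)-{1-(4-benzyloxy-3-methoxyphenyl)-3-[(tert-butyldimethylsilyl)oxy]prop-1-en-2-yl}zinc chloride (zinc cis to the aryl group) | Cl[Zn]/C(CO[Si](C)(C)C(C)(C)C)=C\c1ccc(OCc2ccccc2)c(OC)c1
F4 | step 9 | C9''-O-tert-butyldimethylsilyl ether of 17 (E alkene) | COc1cc(C[C@H]2C(=O)OC[C@@H]2Cc2cc(OC)c(OCc3ccccc3)c(/C(CO[Si](C)(C)C(C)(C)C)=C\c3ccc(OCc4ccccc4)c(OC)c3)c2)ccc1OCc1ccccc1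
F5 | step 10 | C9''-O-triethylsilyl ether of 17 (E alkene) | COc1cc(C[C@H]2C(=O)OC[C@@H]2Cc2cc(OC)c(OCc3ccccc3)c(/C(CO[Si](CC)(CC)CC)=C\c3ccc(OCc4ccccc4)c(OC)c3)c2)ccc1OCc1ccccc1
F6 | step 10 | C9''-O-triethylsilyl ether of 21, (1R,2R) side chain | COc1cc(C[C@H]2C(=O)OC[C@@H]2Cc2cc(OC)c(OCc3ccccc3)c([C@H](CO[Si](CC)(CC)CC)[C@@H](O)c3ccc(OCc4ccccc4)c(OC)c3)c2)ccc1OCc1ccccc1
F7 | step 11 | C7'',C9''-bis-O-tert-butyldimethylsilyl ether of 21 | COc1cc(C[C@H]2C(=O)OC[C@@H]2Cc2cc(OC)c(OCc3ccccc3)c([C@H](CO[Si](C)(C)C(C)(C)C)[C@@H](O[Si](C)(C)C(C)(C)C)c3ccc(OCc4ccccc4)c(OC)c3)c2)ccc1OCc1ccccc1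
F8 | step 11 | C7'',C9''-bis-O-tert-butyldimethylsilyl ether of 22 | COc1cc(C[C@H]2C(=O)OC[C@@H]2Cc2cc(OC)c(O)c([C@H](CO[Si](C)(C)C(C)(C)C)[C@@H](O[Si](C)(C)C(C)(C)C)c3ccc(O)c(OC)c3)c2)ccc1O
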